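(The constants used here are invented; the rest is arithmetic.)

I had to choose the next run.

all flasks: substrate 0.091 M; partner 1.50 equiv; solid reagent 1.50 equiv; time 2.5 min
- amber: at 5 °C until 30 s, from then on at 35 °C
- blue: temperature 35 °C
- red: temperature 5 °C

    2 open intermediate → homo product (k1 = 0.096 M⁻¹ s⁻¹, Ea1 = 67.0 kJ mol⁻¹)
    open intermediate + second intermediate → target (k2 = 0.22 M⁻¹ s⁻¹, Ea2 = 48.0 kJ mol⁻¹)
    substrate + reagent → open intermediate (k3 = 0.39 M⁻¹ s⁻¹, Ea3 = 41.0 kJ mol⁻¹)
    reagent + partner → second intermediate (k4 = 0.23 M⁻¹ s⁻¹, Ea4 = 65.0 kJ mol⁻¹)
    solid reagent ⇌ reagent, rate k5*(cs5 - [reagent]) while solid is left; crystals form when [reagent] > cs5 (cs5 = 33 mM, k5 = 0.10 s⁻¹)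
    (constants at 35 °C)

- in percentages every species weighs as the substrate in it: one homo product counts as two
- for a step with 2 of a species take k times the square, and two of it per event
- as a solid, counted per litre of solution: solid reagent
- at 35 °C the constants are as listed, elsewhere as the activation energies make them
- at the start none of the solid reagent is in solution

- which flask leads in amount of target, in percent of the substrate charged ("all alike" within 1.5 percentage points) (amber / blue / red / all alike)
- how much target is there at the end, in percent of the substrate charged: amber
- how much target is there at the end, in percent of the substrate charged: blue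
- how much target is there at the end, in percent of the substrate charged: red

Target forms from two intermediates, and both start at zero. I therefore wanted to know when each flask leaves its waiting stage. First I took the constants down to 5 °C:

k(coupling to target) = 0.0292 M⁻¹ s⁻¹
k(substrate + reagent) = 0.0694 M⁻¹ s⁻¹
k(reagent + partner) = 0.0149 M⁻¹ s⁻¹

The solid feeds reagent while substrate and partner draw it off. With both charges taken as whole, feed meets draw at these levels:

[reagent], red = 30.5 mM
[reagent], blue = 19.8 mM

At such a level [open intermediate] and [second intermediate] both grow in proportion to time. Coupling then eats second intermediate as fast as it forms when k(coupling) × k(substrate + reagent) × [substrate] × [reagent] × t² reaches 1. I solved this for t in each flask: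

t, red = 7.04 min
t, blue = 1.34 min

I called this the coupling time, the end of the induction period for target. Before it, target grows with the cube of the time.

Red runs 2.5 min, shorter than its coupling time. The cube rule gave me 0.430% of target for red. Blue runs longer than its coupling time, so the cube rule no longer applied there and I stopped reckoning it. Amber keeps 2.00 min warm, longer than blue's coupling time but shorter than blue's whole run. My order was blue, amber, red, and I decided to drop the cold start.

The forecast gave 22.8% for amber, 26.9% for blue and 0.33% for red, with blue ahead, and began from “Reagent supply is dissolution-limited”.

The simulation gave 22.2% for amber, 26.5% for blue and 0.304% for red, so blue led, and red came in below my cube figure.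

In red, the coupling time of 7.04 min lay beyond the run of 2.5 min, and at 0.380 min the half-life of second intermediate by coupling was 150 min, far longer than the run, while at the end red held 25.3% open intermediate and, of the second intermediate, 0.00824 M, beside 0.304% target. The same red flask left until 10 min, past that coupling time, held 10.7% target.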